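Chain carbons are numbered C1' (carbinol on pyrogallol ring B) to C14' (benzylic on resorcinol ring A). The 22-membered ring is opened at the unactivated C3'–C4' methylene–methylene bond. C3' lies two atoms from C1', so it can be the terminus of a vinyl carbinol. C4' is a hex-5-enyl position relative to the E-alkene C8'=C9', so it must never become a radical. The key step therefore hydroborates the vinyl group with 9-BBN and couples the primary alkylborane with the primary bromide at C4' in a palladium-catalysed alkyl–alkyl Suzuki–Miyaura macrocyclisation. The precursor is a diaryl ether bearing an (R)-silyloxyallyl group on ring B and an (E)-11-bromoundec-6-enyl chain on ring A.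

Key step: step 9

Remark on the chemistry: the carbinol centre C1' of the target is R (OH > aryl > CH2 > H). Compounds 1, 2, 8 and 11 are taken as purchasable. TIPS is chosen for the phenols because aryl TIPS ethers should survive the aqueous phosphate of steps 8 and 9.

Step 1
Reactants: 1 syringaldehyde (4-hydroxy-3,5-dimethoxybenzaldehyde); 2 1-bromo-3-iodo-5-methoxybenzene
Product: 3 4-(3-bromo-5-methoxyphenoxy)-3,5-dimethoxybenzaldehyde
Conditions: CuI (10 mol%), picolinic acid (20 mol%), K3PO4, DMSO, 90 °C
Reagents that add atoms: none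
Why: Ullmann-type copper-catalysed C–O coupling with a ligand system suited to hindered phenols should engage the aryl iodide of 2 and leave its bromide as the later handle for the chain.

Step 2
Reactants: 3
Product: 4 4-(3-bromo-5-hydroxyphenoxy)-3,5-dihydroxybenzaldehyde
Conditions: BBr3 (excess), CH2Cl2, −78 °C to rt; then H2O
Reagents that add atoms: none
Why: Lewis acid-mediated aryl methyl ether cleavage should remove all three methyl groups while the diaryl ether, the aryl bromide and the aldehyde remain, so that fluoride-labile groups can be put on.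

Step 3
Reactants: 4
Product: 5 4-[3-bromo-5-(triisopropylsilyloxy)phenoxy]-3,5-bis(triisopropylsilyloxy)benzaldehyde
Conditions: TIPSCl, imidazole, DMAP (cat.), DMF, rt to 40 °C
Reagents that add atoms: triisopropylsilyl chloride, CC(C)[Si](Cl)(C(C)C)C(C)C
Why: Phenol silylation gives aryl TIPS ethers, which should tolerate organozinc, 9-BBN and aqueous phosphate and be removed by fluoride at the end.

Step 4
Reactants: 5
Product: 6 (R)-1-{4-[3-bromo-5-(triisopropylsilyloxy)phenoxy]-3,5-bis(triisopropylsilyloxy)phenyl}prop-2-en-1-ol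
Conditions: CH2=CHMgBr, ZnCl2, THF, then 1,4-dioxane and filtration of the magnesium salts; (2R)-(+)-3-exo-(dimethylamino)isoborneol [(+)-DAIB] (10 mol%), toluene, 0 °C; aq NH4Cl
Reagents that add atoms: vinylmagnesium bromide, C=C[Mg]Br
Why: Amino alcohol-catalysed enantioselective addition of a vinylzinc reagent to an aromatic aldehyde is used; because (−)-DAIB delivers alkyl groups to the Si face of aromatic aldehydes, (+)-DAIB should deliver vinyl to the Re face and set C1' as R.

Step 5
Reactants: 6
Product: 7 (R)-tert-butyldimethylsilyl ether of 6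
Conditions: TBSCl, imidazole, DMF, rt
Reagents that add atoms: tert-butyldimethylsilyl chloride, CC(C)(C)[Si](C)(C)Cl
Why: Standard silylation of the secondary allylic benzylic alcohol masks the C1' hydroxyl for the hydroboration and cross-coupling steps without touching the stereocentre.

Step 6
Reactants: 8 6-bromohex-1-yne
Product: 10 (E)-6-bromo-1-iodohex-1-ene, via alkenylzirconocene chloride 9 (not isolated)
Conditions: Cp2Zr(H)Cl, CH2Cl2, rt; then I2, 0 °C
Reagents that add atoms: iodine, II
Why: Hydrozirconation of a terminal alkyne is a syn, anti-Markovnikov addition and iodinolysis of the C–Zr bond proceeds with retention, so the E-vinyl iodide should form with the primary bromide untouched.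

Step 7
Reactants: 10; 11 5-bromopent-1-ene
Product: 13 (E)-11-bromoundeca-1,6-diene, via pent-4-enylzinc bromide 12 (not isolated)
Conditions: 11, Zn, LiCl, THF, 50 °C; then 10, Pd(dppf)Cl2 (3 mol%), THF, rt
Reagents that add atoms: none
Why: Negishi coupling of an alkenyl iodide with a primary alkylzinc bromide proceeds with retention of alkene geometry and fixes the E-C8'=C9' bond, the alkyl bromide being inert to this catalyst at rt.

Step 8
Reactants: 7; 13
Product: 15 seco bromide (ring A carries the (E)-11-bromoundec-6-enyl chain; ring B carries the (R)-1-(tert-butyldimethylsilyloxy)prop-2-enyl group), via B-alkyl-9-BBN 14 (not isolated)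
Conditions: 13 (slight excess over 9-BBN), 9-BBN, THF, 0 °C to rt; then 7, Pd(dppf)Cl2 (5 mol%), K3PO4 (3 M aq), THF/DMF, 50 °C
Reagents that add atoms: none
Why: B-alkyl Suzuki–Miyaura coupling is used: 9-BBN should add only to the terminal alkene of 13, no B–H is left to reach the vinyl group of 7, and Pd(dppf)Cl2 activates the aryl bromide but not the primary alkyl bromide.

Step 9
Reactants: 15
Product: 17 tetrasilylated macrocycle (R at C1'; E at C8'=C9'), via C3' alkylborane 16 (not isolated)
Conditions: 9-BBN (1.1 equiv), THF, rt; then slow addition to Pd(OAc)2 (20 mol%), PCy3 (40 mol%), K3PO4·H2O, THF, rt, about 2 mM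
Reagents that add atoms: none
Why: 9-BBN adds syn and anti-Markovnikov to the monosubstituted C2'=C3' alkene to put boron on C3' (16); zerovalent palladium bearing PCy3 then inserts into the primary C4'–Br bond by an SN2-type two-electron oxidative addition, the hydroxide-activated borate transfers its primary alkyl group, and reductive elimination forms C3'–C4'. The closest known reaction type is the Pd/PCy3-catalysed Suzuki–Miyaura coupling of unactivated primary alkyl bromides with B-alkyl-9-BBN reagents, run here intramolecularly after the pattern of sp2–sp3 B-alkyl Suzuki macrocyclisations. The 22-membered ring closes end to end (formally 22-exo-tet at C4'), aided by slow addition at high dilution and by the diaryl ether, which already holds both chain ends on one scaffold. No stereocentre is created: C1' should stay R because boron is γ to the silyloxy group and cannot eliminate it, and C8'=C9' should stay E because it takes no part. Two selectivities are needed: 9-BBN must take the terminal vinyl group and leave the 1,2-disubstituted C8'=C9' alkene, which its strong preference for monosubstituted alkenes secures, and C4' must stay a closed-shell centre because a C4' radical would cyclise 5-exo onto C8', which is why the bromide sits at C4' under palladium and not under nickel or photoredox activation.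

Step 10
Reactants: 17
Product: 18 target
Conditions: Bu4NF, AcOH, THF, 0 °C to rt
Reagents that add atoms: none
Why: Fluoride-mediated global desilylation should cleave the three aryl TIPS ethers and the benzylic TBS ether, with acetic acid buffering the phenoxides so that the E-alkene and the R carbinol are not disturbed.

Compound list
1 | syringaldehyde (4-hydroxy-3,5-dimethoxybenzaldehyde) | COc1cc(C=O)cc(OC)c1O | starting material
2 | 1-bromo-3-iodo-5-methoxybenzene | COc1cc(Br)cc(I)c1 | starting material
3 | 4-(3-bromo-5-methoxyphenoxy)-3,5-dimethoxybenzaldehyde | COc1cc(Br)cc(c1)Oc1c(OC)cc(C=O)cc1OC | intermediate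
4 | 4-(3-bromo-5-hydroxyphenoxy)-3,5-dihydroxybenzaldehyde | Oc1cc(Br)cc(c1)Oc1c(O)cc(C=O)cc1O | intermediate
5 | 4-[3-bromo-5-(triisopropylsilyloxy)phenoxy]-3,5-bis(triisopropylsilyloxy)benzaldehyde | CC(C)[Si](C(C)C)(C(C)C)Oc1cc(Br)cc(c1)Oc1c(O[Si](C(C)C)(C(C)C)C(C)C)cc(C=O)cc1O[Si](C(C)C)(C(C)C)C(C)C | intermediate
6 | (R)-1-{4-[3-bromo-5-(triisopropylsilyloxy)phenoxy]-3,5-bis(triisopropylsilyloxy)phenyl}prop-2-en-1-ol | CC(C)[Si](C(C)C)(C(C)C)Oc1cc(Br)cc(c1)Oc1c(O[Si](C(C)C)(C(C)C)C(C)C)cc(cc1O[Si](C(C)C)(C(C)C)C(C)C)[C@H](O)C=C | intermediate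
7 | (R)-tert-butyldimethylsilyl ether of 6 | CC(C)[Si](C(C)C)(C(C)C)Oc1cc(Br)cc(c1)Oc1c(O[Si](C(C)C)(C(C)C)C(C)C)cc(cc1O[Si](C(C)C)(C(C)C)C(C)C)[C@H](O[Si](C)(C)C(C)(C)C)C=C | intermediate
8 | 6-bromohex-1-yne | C#CCCCCBr | starting material
9 | chloro[(E)-6-bromohex-1-enyl]zirconocene | Cl[Zr](/C=C/CCCCBr)(C1C=CC=C1)C1C=CC=C1 | intermediate (not isolated)
10 | (E)-6-bromo-1-iodohex-1-ene | I/C=C/CCCCBr | intermediate
11 | 5-bromopent-1-ene | C=CCCCBr | starting material
12 | pent-4-enylzinc bromide | C=CCCC[Zn]Br | intermediate (not isolated)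
13 | (E)-11-bromoundeca-1,6-diene | C=CCCC/C=C/CCCCBr | intermediate
14 | 9-[(E)-11-bromoundec-6-enyl]-9-borabicyclo[3.3.1]nonane | BrCCCC/C=C/CCCCCB1C2CCCC1CCC2 | intermediate (not isolated)
15 | seco bromide: ring A with (E)-11-bromoundec-6-enyl chain, ring B with (R)-1-(tert-butyldimethylsilyloxy)prop-2-enyl group, three aryl TIPS ethers | CC(C)[Si](C(C)C)(C(C)C)Oc1cc(CCCCC/C=C/CCCCBr)cc(c1)Oc1c(O[Si](C(C)C)(C(C)C)C(C)C)cc(cc1O[Si](C(C)C)(C(C)C)C(C)C)[C@H](O[Si](C)(C)C(C)(C)C)C=C | intermediate
16 | C3' 9-BBN alkylborane of 15 | CC(C)[Si](C(C)C)(C(C)C)Oc1cc(CCCCC/C=C/CCCCBr)cc(c1)Oc1c(O[Si](C(C)C)(C(C)C)C(C)C)cc(cc1O[Si](C(C)C)(C(C)C)C(C)C)[C@H](O[Si](C)(C)C(C)(C)C)CCB1C2CCCC1CCC2 | intermediate (not isolated)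
17 | tetrasilylated macrocycle (R, E): tris(TIPS) ether and C1' TBS ether of the target | CC(C)[Si](C(C)C)(C(C)C)Oc1cc2cc(c1)Oc1c(O[Si](C(C)C)(C(C)C)C(C)C)cc(cc1O[Si](C(C)C)(C(C)C)C(C)C)[C@H](O[Si](C)(C)C(C)(C)C)CCCCCC/C=C/CCCCC2 | intermediate
18 | target | Oc1cc2cc(c1)Oc1c(O)cc(cc1O)[C@H](O)CCCCCC/C=C/CCCCC2 | target

Total step count: 10. Longest linear sequence: 8 (steps 1, 2, 3, 4, 5, 8, 9, 10).

Steps most likely to fail

Step 9. The alkylpalladium species at C4' must wait for an intramolecular transmetalation at high dilution. β-Hydride elimination to a terminal alkene, intermolecular coupling to oligomers, or insertion of the C8'=C9' alkene into the Pd–C4' bond may therefore outrun ring closure. The fallback forms the same bond by carbanion alkylation. It sets out from compound 15 through its borane 16, which is oxidised with NaBO3·4H2O instead of being coupled, to give bromo alcohol F1. PhSO2Na in DMF replaces the bromide to give hydroxy sulfone F2, and I2, PPh3 and imidazole in CH2Cl2 give iodo sulfone F3. Slow addition of F3 to KN(SiMe3)2 in THF at −78 °C to 0 °C under high dilution should alkylate the sulfonyl carbanion at C4' with the C3' iodide and give macrocyclic sulfone F4 as a mixture at C4'. Reductive desulfonylation with Na(Hg) and Na2HPO4 in MeOH/THF at −20 °C removes that centre and comes back to the route at compound 17.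

Step 4. Facial selectivity may be eroded by uncatalysed background addition promoted by residual magnesium salts, so that 6 forms in insufficient enantiomeric purity.

Step 1. The phenoxide of 1 is hindered by two ortho methoxy groups and deactivated by the para formyl group, so C–O bond formation may be slow, and protodehalogenation or reaction at the bromide may take over at the temperature needed. The fallback sets out from compound 1 and uses a Chan–Lam coupling with (3-bromo-5-methoxyphenyl)boronic acid F5 (Cu(OAc)2, pyridine, 4 Å molecular sieves, CH2Cl2, air, rt). This oxidative coupling runs at room temperature and is suited to 2,6-disubstituted phenols. It comes back to the route at compound 3.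

Further compounds
F1 | step 9 | bromo alcohol: 15 with the vinyl group converted to CH2CH2OH | CC(C)[Si](C(C)C)(C(C)C)Oc1cc(CCCCC/C=C/CCCCBr)cc(c1)Oc1c(O[Si](C(C)C)(C(C)C)C(C)C)cc(cc1O[Si](C(C)C)(C(C)C)C(C)C)[C@H](O[Si](C)(C)C(C)(C)C)CCO
F2 | step 9 | hydroxy sulfone: F1 with Br replaced by phenylsulfonyl | CC(C)[Si](C(C)C)(C(C)C)Oc1cc(CCCCC/C=C/CCCCS(=O)(=O)c2ccccc2)cc(c1)Oc1c(O[Si](C(C)C)(C(C)C)C(C)C)cc(cc1O[Si](C(C)C)(C(C)C)C(C)C)[C@H](O[Si](C)(C)C(C)(C)C)CCO
F3 | step 9 | iodo sulfone: F2 with OH replaced by I | CC(C)[Si](C(C)C)(C(C)C)Oc1cc(CCCCC/C=C/CCCCS(=O)(=O)c2ccccc2)cc(c1)Oc1c(O[Si](C(C)C)(C(C)C)C(C)C)cc(cc1O[Si](C(C)C)(C(C)C)C(C)C)[C@H](O[Si](C)(C)C(C)(C)C)CCI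
F4 | step 9 | macrocyclic sulfone: 17 with phenylsulfonyl on C4' | CC(C)[Si](C(C)C)(C(C)C)Oc1cc2cc(c1)Oc1c(O[Si](C(C)C)(C(C)C)C(C)C)cc(cc1O[Si](C(C)C)(C(C)C)C(C)C)[C@H](O[Si](C)(C)C(C)(C)C)CCC(S(=O)(=O)c3ccccc3)CCC/C=C/CCCCC2
F5 | step 1 | (3-bromo-5-methoxyphenyl)boronic acid (purchased) | COc1cc(Br)cc(B(O)O)c1
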